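The numbers in the tables were generated by integration with made-up constants; noise was put on by code.

Start with the easy step. Electrophile plus nucleophile gives product and acid set free, and the nucleophile charge 0.390 M exceeds the electrophile charge 0.30 M. With just that step, electrophile is the limiting reagent and the flask heads for 100 percent of the electrophile charged.

| setting | alpha | theta | delta | flask |
|---|---|---|---|---|
| electrophile | 0.30 M | 0.30 M | 0.45 M | 0.30 M |
| nucleophile | 0.20 M | 0.78 M | 0.39 M | 0.390 M |
| gas | 26 mM (held) | 26 mM (held) | 26 mM (held) | 26 mM (held) |
| remark | run made earlier | run made earlier | run made earlier |  |
| time |  |  |  | 8.0 h |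

- alpha (time / h: product / %): 0.833: 29; 1.33: 28; 2.00: 32; 2.50: 39; 4.00: 42; 6.00: 46; 10.0: 53
- theta (time / h: product / %): 0.833: 77; 1.33: 86; 2.00: 94; 2.50: 94; 4.00: 98; 6.00: 99; 10.0: 103
- delta (time / h: product / %): 2.00: 47; 4.00: 54; 6.00: 56; 8.00: 58; 10.0: 62

(readings scatter by 1.5 percentage points)

- at the start none of free base is dissolved
- the numbers in the tables scatter by 1.5 percentage points (one standard deviation)
- what may be going on: electrophile + nucleophile -> acid set free + product; nucleophile + acid set free <-> protonated nucleophile; acid set free + free base <-> salt of the base; gas <-> free base

- how much product there is at 8.0 h, in percent of the electrophile charged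
- concentration of free base in solution at 4.0 h, in percent of saturation
- the change that raises the amount of product at 8.0 h, in percent of the electrophile charged most ("none" if none brings more than 2 percentage points) (autumn / spring / noon / none)
- amount of product at 8.0 h, in percent of the electrophile charged, after autumn

- autumn: doubling the saturation concentration of gas, all else as stated
- spring: doubling the amount of nucleophile, all else as stated
- noon: doubling the transfer coefficient of the gas, all else as stated

Now add the second process. Acid set free takes up nucleophile as protonated nucleophile, so until free base takes part each product costs two nucleophiles, and alpha slows near 32% at 2.00 h, a reading whose product equals half of its nucleophile charge. Call the nucleophile charge divided by two electrophile charges the burst ceiling: 65.0% in this flask. For alpha it gives 33.3%. For delta it gives 43.3%, against a reading of 47% at 2.00 h. Theta's ceiling of 130% stands above 100, and theta reads 99% at 6.00 h.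

Last comes the gas. As free base it can take acid set free and hand nucleophile back, and the readings do creep past the ceiling: alpha reads 0.00788 M/h, delta 0.00844 M/h, nearly equal although delta was charged with 0.45 M of electrophile and 0.39 M of nucleophile, alpha with 0.30 M and 0.20 M. Taking the burst in this flask as over at alpha's 2.00 h and adding alpha's creep for the 6.00 h that follow, my reckoning for this flask lands at 80.8%.

The forecast stands higher at 83%, with free base at 12% of saturation, spring as the best change and 93% after autumn. Its ground is that “free base stays well below saturation”.

The flask gives 79.0%, with free base at 72.4% of saturation at 4.0 h, not 12%. Autumn brings 82.1%, a gain of 3.1 percentage points where the forecast expected 10 points, and spring is best, as forecast, with a gain of 21 points. In this flask product crosses the ceiling of 65.0% between 61.3% at 2.00 h and 70.0% at 4.00 h.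

    electrophile + nucleophile → acid set free + product (k = 0.0610 /M/min)
    nucleophile + acid set free ⇌ protonated nucleophile, settled at all times (K = 170 /M)
    acid set free + free base ⇌ salt of the base (K = 1.90 × 10⁶ /M, k = 0.310 /M/min)
    gas ⇌ free base, rate k4*(csat - [free base]) (kL = 0.0240 /min)

For the neighbour flask with 1.2 M of electrophile, the ceiling is 16.2%, and adding alpha's creep gives 20.2%. That flask computes to 28.1% at 8.0 h, above this reckoning, with 0.65% of its nucleophile charge unbound.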